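## The problem

The target is a phenylcoumaran neolignan built on a 2,3-dihydrobenzofuran. Ring A (the benzo ring) carries a methoxy group at C7 and an (E)-propenoic acid at C5. Ring B (the dihydrofuran) carries a hydroxymethyl group at C3 and a 4-hydroxy-3,5-dimethoxyphenyl group (ring C) at C2. The skeletal task is ring B, that is, the O1–C2 and C2–C3 bonds, together with two contiguous stereocentres, 2S and 3R, in a trans relationship. The two centres are not equal partners. C2 is a benzylic ether carbon para to a free phenol and can open reversibly through a para-quinone methide of ring C, so under acid or base it relaxes to the trans arrangement dictated by C3. C3 has no acidifying neighbour, cannot be corrected later and therefore carries the absolute configuration. The fragile functions are the oxidisable syringyl phenol, the C2–O bond (hydrogenolysis, ionic reduction, strong acid), the acrylic acid (conjugate addition, hydrogenation, esterification in acidic alcohols) and the primary alcohol. This excludes hydrogenolytic deprotection and argues for a late side-chain installation and acid-labile protection. The enabling feature is that C2 is a single carbon bridging O1 and C3, while O1–C7a–C3a–C3 is the heterodiene of an ortho-quinone methide of ring A with C3 as its exocyclic terminus. C2 can therefore arrive with ring C as a one-carbon ylide that forms both ring-B bonds and both stereocentres at once. C5 lies para to O1 and can carry a bromine through that chemistry as a handle for the acrylic acid.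

## Retrosynthesis

**21 to 20 (O–Si and O–CH2OMe).** The last operation only removes the silyl ether from the C3 arm and the methoxymethyl acetal from the ring-C phenol of 20. Keeping the phenol masked until the end matters for two reasons. A free para-phenoxide would expel the sulfide from the benzylsulfonium salt in the annulation, and it would open ring B through a para-quinone methide under the basic Heck conditions. Both groups fall to aqueous acid in one step. The forward reaction must not ionise C2–O irreversibly; any reversible opening returns to the trans isomer because C3 is untouched.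

**20 to 18 and 19 (C5–vinyl bond).** Cutting the aryl–alkene bond removes three carbons and the acid and leads to aryl bromide 18 and acrylic acid 19. The neighbouring choice, carrying an acrylate through the annulation, would offer the ylide and the sulfinate a second Michael acceptor. A bromine para to O1 is inert to carbonate and to sulfonium ylides. The forward step is a Heck reaction on an electron-rich aryl bromide.

**18 to 6 and 14 (C2–C3 and O1–C2, the key cut).** Both ring-B bonds at C2 are cut together, which takes away the ring and both stereocentres. What remains is racemic sulfone 6 (a latent ortho-quinone methide of ring A) and sulfonium salt 14, whose only chirality sits in a recoverable sulfide. Cutting O1–C2 alone would leave C3 to be made separately. Cutting C2–aryl or C3–C3a would give acyclic intermediates that still need ring closure. The forward reaction must control the ylide face (C2), the relative topicity of the addition (C3, trans) and the partitioning of a short-lived alkyl quinone methide.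

**6 to 5, 5 to 2 and 3, 2 to 1 (C–S, C3–C3a, C–I).** The sulfone comes from ortho-hydroxybenzylic alcohol 5 and p-toluenesulfinic acid. Alcohol 5 comes from the aryl Grignard reagent of iodophenol 2 and silyloxyacetaldehyde 3, and 2 from iodination of bromoguaiacol 1. A direct acid condensation of 1, 3 and a sulfinate would be shorter. It is avoided because substitution para to the methoxy group competes and the silyl ether would not survive the acid needed. The stepwise route fixes the regiochemistry through the halogen.

**14 to 13 and 9; 13 to 12, 11 and 10; 9 to 8 and 7 (S–C and functional-group changes).** The sulfonium salt is the S-alkylation product of C2-symmetric thiolane 9 with benzylic bromide 13. Bromide 13 is reached from syringaldehyde 10 by acetal protection (11), reduction (12) and bromination. Thiolane 9 comes from the (2R,5R)-diol 7 through dimesylate 8 by double inversion. A C2-symmetric sulfide is preferred over an unsymmetrical one because alkylation then gives a single sulfonium salt with no sulfur stereocentre.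

## Roads not taken

**Alternative 1:** Oxypalladation and carbonylation of a 2-hydroxystilbene. The cut is O1–C2 plus the bond from C3 to its one-carbon substituent. Stilbene A1 would be treated with divalent palladium as Pd(OCOCF3)2, a chiral bisoxazoline, CuCl2, CO and methanol, so that the ring-A phenol adds to C2 and the C3–palladium bond is carbonylated to ester A2.
- Merits: it is catalytic in the chiral element, and anti-oxypalladation of the E alkene followed by retentive carbonylation translates alkene geometry into the trans ring. In this respect it is better than the chosen plan, which spends a stoichiometric (though recoverable) chiral sulfide.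
- Weak points:
  - The ring closure is 5-endo onto an internal, electron-rich stilbene, outside the terminal-alkene exo closures on which this chemistry rests.
  - The C3–palladium intermediate has a syn hydrogen at C2, so β-hydride elimination to the aromatic 2-arylbenzofuran competes with CO capture.
  - The oxidising copper/palladium medium threatens the phenol.
  - A2 has an acidic C3–H next to the ester, so base can open the ring by β-elimination and erode the centre that carries the absolute configuration.
- Step economy: after A2 the ester must still be reduced, the pivalate removed, the acetal unmasked and the aldehyde homologated, so no steps are saved.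
- Comparison: the chosen plan sets against the catalytic advantage a non-epimerisable C3 substituent from the start, a ring closure of a favoured mode and a two-step endgame.

**Alternative 2:** Stereoconvergent para-quinone methide oxa-cyclisation. Only O1–C2 is cut. Mild acid ionises the benzylic alcohol of diol A3 (either carbinol epimer) to the syringyl para-quinone methide, and the ring-A phenol closes to trans bromide A4.
- Merits: this is the most reliable ring closure of all four plans. It uses the thermodynamic trans preference, tolerates a carbinol mixture and leaves only a Heck reaction after A4. In certainty of the ring-forming step it is better than the chosen plan.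
- Weak points: the absolute stereochemistry is moved, not solved. The ring-A benzylic centre of A3 must be made enantioselectively beforehand, for instance by an auxiliary-controlled aldol with attachment, reductive removal and protecting-group traffic. This makes the sequence more linear and several steps longer, and the final Heck reaction would run on a free phenol prone to base-triggered ring opening.
- Comparison: the chosen plan creates C3, C2 and the ring in one convergent step from a racemic and an achiral fragment. It also keeps this alternative's thermodynamic argument as a safety net in its last step.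

**Alternative 3:** Three-component conjunctive coupling across an alkenyl boronate. The cuts are C2–aryl (ring C) and C3–C3a. The aryllithium from A6 adds to alkenyl boronic ester A5, and the boronate complex reacts with aryl iodide A7 under Pd(OAc)2 and a chiral MandyPhos ligand. Ring C migrates from boron to C2 while palladium delivers ring A to C3, giving boronic ester A8.
- Merits: it is catalytic and enantioselective, highly modular, and builds both C–C bonds to the two aryl rings in one step. Its pedigree for absolute control at C3 is stronger than that of a stoichiometric ylide.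
- Weak points:
  - The key step does not close ring B. A8 still needs C–B oxidation, unmasking of the ring-A phenol and an ionising closure. The configuration installed at the boron-bearing carbon is then overwritten thermodynamically, so half of the induced stereochemistry is redundant.
  - β-Substituted alkenyl boronates and an ortho,ortho-flanked aryl iodide (halide inhibition, steric hindrance) are demanding cases for this coupling.
  - The acetal must still be converted into the acrylic acid.
- Comparison: the sequence after the key step is clearly longer than in the chosen plan. The chosen plan accepts a less proven stereocontrol element in exchange for forming the ring and both centres at once and finishing in two steps.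

Key step: step 10

Assumption (stereochemical sense): the thiolanium benzylide is taken to react on the same face as in carbonyl epoxidation with this sulfide class. With the substituent priorities at C2 this calls for the (2S,5S) sulfide to reach 2S,3R; if the sense proved opposite, the antipodal sulfide from (2S,5S)-hexane-2,5-diol would be used.

Assumption (supply): compounds 1, 3, 7, 10 and 19 are taken as catalogue materials.

## Route

Step 1
Reactants: 1 4-bromo-2-methoxyphenol
Product: 2 4-bromo-2-iodo-6-methoxyphenol
Conditions: NaI, NaOH, aq. NaOCl, MeOH, 0 °C
Reagents that add atoms: sodium iodide, [Na+].[I-]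
Why: Electrophilic aromatic iodination of the phenoxide by hypoiodite formed in situ; the para position is blocked by bromine and C6 is the only free position ortho to the phenoxide oxygen, so one regioisomer is expected.

Step 2
Reactants: 2 4-bromo-2-iodo-6-methoxyphenol; 3 (tert-butyldimethylsilyloxy)acetaldehyde
Product: 5 rac-1-(5-bromo-2-hydroxy-3-methoxyphenyl)-2-[(tert-butyldimethylsilyl)oxy]ethan-1-ol, via aryl Grignard phenoxide 4 (not isolated)
Conditions: MeMgCl (1.0 equiv), LiCl, THF, −30 °C; i-PrMgCl (1.1 equiv), −30 to 0 °C; then 3, −40 to 0 °C; aq. NH4Cl
Reagents that add atoms: none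
Why: Iodine–magnesium exchange on the magnesium phenoxide, much faster at C–I than at C–Br, followed by 1,2-addition of the aryl Grignard reagent to the aldehyde; the carbinol centre is racemic, which is immaterial because it becomes the trigonal exocyclic carbon of the quinone methide.

Step 3
Reactants: 5 rac-1-(5-bromo-2-hydroxy-3-methoxyphenyl)-2-[(tert-butyldimethylsilyl)oxy]ethan-1-ol
Product: 6 rac-4-bromo-2-{2-[(tert-butyldimethylsilyl)oxy]-1-(4-methylbenzenesulfonyl)ethyl}-6-methoxyphenol
Conditions: p-TolSO2H (1.5 equiv, freshly liberated), 4 Å MS, CH2Cl2, 0 °C to rt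
Reagents that add atoms: p-toluenesulfinic acid, Cc1ccc(cc1)S(=O)O
Why: SN1-type substitution of an ortho-hydroxybenzylic alcohol by a sulfinic acid through the ortho-hydroxybenzyl cation, the standard entry to 2-(1-sulfonylalkyl)phenols; sulfur alkylation gives the sulfone, and anhydrous aprotic conditions at or below room temperature should spare the primary silyl ether. The centre is racemic and is erased in step 10.

Step 4
Reactants: 7 (2R,5R)-hexane-2,5-diol
Product: 8 (2R,5R)-hexane-2,5-diyl dimethanesulfonate
Conditions: MsCl, Et3N, CH2Cl2, −20 to 0 °C
Reagents that add atoms: methanesulfonyl chloride, CS(=O)(=O)Cl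
Why: O-Sulfonylation of both secondary alcohols; the C–O bonds are not touched, so both centres are retained.

Step 5
Reactants: 8 (2R,5R)-hexane-2,5-diyl dimethanesulfonate
Product: 9 (2S,5S)-2,5-dimethylthiolane
Conditions: Na2S·9H2O, DMSO, rt; distillation
Reagents that add atoms: sodium sulfide, [Na+].[Na+].[S-2]
Why: Twofold SN2 displacement by sulfide, first intermolecular and then 5-exo-tet; each carbon is inverted, which turns the R,R diol series into the S,S thiolane.

Step 6
Reactants: 10 syringaldehyde (4-hydroxy-3,5-dimethoxybenzaldehyde)
Product: 11 3,5-dimethoxy-4-(methoxymethoxy)benzaldehyde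
Conditions: MOMCl, i-Pr2NEt, CH2Cl2, 0 °C to rt
Reagents that add atoms: chloromethyl methyl ether, COCCl
Why: O-Alkylation of the phenol (methoxymethyl protection); the acetal withstands hydride, phosphine/halide, carbonate and palladium chemistry and is removed by aqueous acid at the end.

Step 7
Reactants: 11 3,5-dimethoxy-4-(methoxymethoxy)benzaldehyde
Product: 12 [3,5-dimethoxy-4-(methoxymethoxy)phenyl]methanol
Conditions: NaBH4, MeOH, 0 °C
Reagents that add atoms: none
Why: Borohydride reduction of an aryl aldehyde to the benzylic alcohol; no other reducible group is present.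

Step 8
Reactants: 12 [3,5-dimethoxy-4-(methoxymethoxy)phenyl]methanol
Product: 13 5-(bromomethyl)-1,3-dimethoxy-2-(methoxymethoxy)benzene
Conditions: CBr4, PPh3, CH2Cl2, 0 °C
Reagents that add atoms: carbon tetrabromide, BrC(Br)(Br)Br
Why: Appel reaction; neutral conversion of the primary benzylic alcohol into the bromide, chosen over HBr or PBr3 so that the acetal is not exposed to acid.

Step 9
Reactants: 13 5-(bromomethyl)-1,3-dimethoxy-2-(methoxymethoxy)benzene; 9 (2S,5S)-2,5-dimethylthiolane
Product: 14 (2S,5S)-1-{[3,5-dimethoxy-4-(methoxymethoxy)phenyl]methyl}-2,5-dimethylthiolan-1-ium tetrafluoroborate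
Conditions: NaBF4 (5 equiv), CH2Cl2/H2O, rt
Reagents that add atoms: sodium tetrafluoroborate, [Na+].F[B-](F)(F)F
Why: SN2 S-alkylation of the sulfide by the benzylic bromide with in situ exchange to the non-nucleophilic tetrafluoroborate, which suppresses reversal; because the thiolane is C2-symmetric its two lone pairs are equivalent and a single salt without a sulfur stereocentre results.

Step 10
Reactants: 6 rac-4-bromo-2-{2-[(tert-butyldimethylsilyl)oxy]-1-(4-methylbenzenesulfonyl)ethyl}-6-methoxyphenol; 14 (2S,5S)-1-{[3,5-dimethoxy-4-(methoxymethoxy)phenyl]methyl}-2,5-dimethylthiolan-1-ium tetrafluoroborate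
Product: 18 tert-butyl{[(2S,3R)-5-bromo-2-[3,5-dimethoxy-4-(methoxymethoxy)phenyl]-7-methoxy-2,3-dihydro-1-benzofuran-3-yl]methoxy}dimethylsilane (trans), via ortho-quinone methide 15 (not isolated), via sulfonium ylide 16 (not isolated), via anti betaine 17 (not isolated)
Conditions: 14 (1.3 equiv), Cs2CO3 (3 equiv), CH2Cl2, 0 °C to rt; 6 added slowly over several hours
Reagents that add atoms: none
Why: Proposed new method: Cs2CO3 deprotonates the phenol of 6, sulfinate leaves to give ortho-quinone methide 15, and the same base converts 14 into the semi-stabilised benzylide 16; the ylide carbon adds 1,4 to the exocyclic carbon of 15 (C2–C3), ring A rearomatises to phenoxide betaine 17, and the phenoxide displaces the neutral thiolane at the benzylic sulfonium carbon with inversion (O1–C2). The closest known reaction type is the carbonate-mediated formal [4+1] annulation of ortho-quinone methides from 2-(1-sulfonylalkyl)phenols with carbonyl-stabilised sulfonium ylides to trans-2,3-dihydrobenzofurans, together with reagent-controlled epoxidation, aziridination and cyclopropanation by benzylides of chiral sulfides; the extension is the union of an aryl-substituted ylide on a chiral sulfide with an alkyl-substituted quinone methide. Ring B, the only ring formed, closes in a 5-exo-tet mode. C2 is controlled by the C2-symmetric thiolane: the ylide holds ring C away from the thiolane ring, the methyl group cis to the ylide carbon shields one face, and the invertive closure turns the resulting sulfonium-bearing centre into 2S. C3 is set in the carbon–carbon bond formation by the relative topicity of the partners, the E quinone methide and the bulky sulfonium group favouring the anti betaine in which ring C and the silyloxymethyl arm end on opposite faces. The step needs 1,4-addition to outrun tautomerisation of 15 to an enol ether and O-benzylation of the phenoxide by 14; slow addition of 6 to excess 14 and base, reversible return of sulfinate to 15 and the hindered 2,6-disubstituted phenoxide serve this purpose. The aryl bromide, the silyl ether and the acetal are inert to carbonate at room temperature, and the liberated sulfide can be recovered.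

Step 11
Reactants: 18 tert-butyl{[(2S,3R)-5-bromo-2-[3,5-dimethoxy-4-(methoxymethoxy)phenyl]-7-methoxy-2,3-dihydro-1-benzofuran-3-yl]methoxy}dimethylsilane; 19 acrylic acid
Product: 20 (2E)-3-[(2S,3R)-3-{[(tert-butyldimethylsilyl)oxy]methyl}-2-[3,5-dimethoxy-4-(methoxymethoxy)phenyl]-7-methoxy-2,3-dihydro-1-benzofuran-5-yl]prop-2-enoic acid
Conditions: Pd(OAc)2 (5 mol %), P(o-tol)3 (10 mol %), Et3N, DMF, 100 °C; mildly acidic work-up (pH 4)
Reagents that add atoms: none
Why: Heck reaction of the aryl bromide with acrylic acid as its ammonium salt; syn insertion and syn β-hydride elimination give the E cinnamic acid, and with the ring-C phenol masked ring B cannot open through a quinone methide under the amine base, so both stereocentres are untouched.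

Step 12
Reactants: 20 (2E)-3-[(2S,3R)-3-{[(tert-butyldimethylsilyl)oxy]methyl}-2-[3,5-dimethoxy-4-(methoxymethoxy)phenyl]-7-methoxy-2,3-dihydro-1-benzofuran-5-yl]prop-2-enoic acid
Product: 21 (2E)-3-[(2S,3R)-2-(4-hydroxy-3,5-dimethoxyphenyl)-3-(hydroxymethyl)-7-methoxy-2,3-dihydro-1-benzofuran-5-yl]prop-2-enoic acid (CNP0224723.1)
Conditions: 3 M aq. HCl, THF, 45 °C
Reagents that add atoms: none
Why: Acid hydrolysis of the primary silyl ether and of the phenolic methoxymethyl acetal in an alcohol-free medium, so that the acid is not esterified; if the C2–O bond ionises reversibly through the ring-C para-quinone methide, reclosure gives the thermodynamically preferred trans isomer with C3 unchanged.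

## Compound list

1 | 4-bromo-2-methoxyphenol | COc1cc(Br)ccc1O | starting material
2 | 4-bromo-2-iodo-6-methoxyphenol | COc1cc(Br)cc(I)c1O | intermediate
3 | (tert-butyldimethylsilyloxy)acetaldehyde | O=CCO[Si](C)(C)C(C)(C)C | starting material
4 | chloromagnesium 4-bromo-2-(chloromagnesio)-6-methoxyphenoxide (aryl Grignard phenoxide, not isolated) | COc1cc(Br)cc([Mg]Cl)c1O[Mg]Cl | intermediate
5 | rac-1-(5-bromo-2-hydroxy-3-methoxyphenyl)-2-[(tert-butyldimethylsilyl)oxy]ethan-1-ol | COc1cc(Br)cc(C(O)CO[Si](C)(C)C(C)(C)C)c1O | intermediate
6 | rac-4-bromo-2-{2-[(tert-butyldimethylsilyl)oxy]-1-(4-methylbenzenesulfonyl)ethyl}-6-methoxyphenol | Cc1ccc(cc1)S(=O)(=O)C(CO[Si](C)(C)C(C)(C)C)c1cc(Br)cc(OC)c1O | intermediate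
7 | (2R,5R)-hexane-2,5-diol | C[C@@H](O)CC[C@@H](C)O | starting material
8 | (2R,5R)-hexane-2,5-diyl dimethanesulfonate | C[C@@H](OS(C)(=O)=O)CC[C@@H](C)OS(C)(=O)=O | intermediate
9 | (2S,5S)-2,5-dimethylthiolane | C[C@H]1CC[C@H](C)S1 | intermediate
10 | syringaldehyde (4-hydroxy-3,5-dimethoxybenzaldehyde) | COc1cc(C=O)cc(OC)c1O | starting material
11 | 3,5-dimethoxy-4-(methoxymethoxy)benzaldehyde | COCOc1c(OC)cc(C=O)cc1OC | intermediate
12 | [3,5-dimethoxy-4-(methoxymethoxy)phenyl]methanol | COCOc1c(OC)cc(CO)cc1OC | intermediate
13 | 5-(bromomethyl)-1,3-dimethoxy-2-(methoxymethoxy)benzene | COCOc1c(OC)cc(CBr)cc1OC | intermediate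
14 | (2S,5S)-1-{[3,5-dimethoxy-4-(methoxymethoxy)phenyl]methyl}-2,5-dimethylthiolan-1-ium tetrafluoroborate | C[C@H]1CC[C@H](C)[S+]1Cc1cc(OC)c(OCOC)c(OC)c1.F[B-](F)(F)F | intermediate
15 | (6E)-4-bromo-6-{2-[(tert-butyldimethylsilyl)oxy]ethylidene}-2-methoxycyclohexa-2,4-dien-1-one (ortho-quinone methide, not isolated) | COC1=CC(Br)=C/C(=C\CO[Si](C)(C)C(C)(C)C)C1=O | intermediate
16 | (2S,5S)-1-{[3,5-dimethoxy-4-(methoxymethoxy)phenyl]methanidyl}-2,5-dimethylthiolan-1-ium (sulfonium benzylide, not isolated) | C[C@H]1CC[C@H](C)[S+]1[CH-]c1cc(OC)c(OCOC)c(OC)c1 | intermediate
17 | 4-bromo-2-[(1R,2R)-3-[(tert-butyldimethylsilyl)oxy]-1-[3,5-dimethoxy-4-(methoxymethoxy)phenyl]-1-[(2S,5S)-2,5-dimethylthiolan-1-ium-1-yl]propan-2-yl]-6-methoxyphenolate (anti betaine, not isolated) | COc1cc([C@@H]([C@@H](CO[Si](C)(C)C(C)(C)C)c2cc(Br)cc(OC)c2[O-])[S+]2[C@@H](C)CC[C@@H]2C)cc(OC)c1OCOC | intermediate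
18 | tert-butyl{[(2S,3R)-5-bromo-2-[3,5-dimethoxy-4-(methoxymethoxy)phenyl]-7-methoxy-2,3-dihydro-1-benzofuran-3-yl]methoxy}dimethylsilane (trans) | COc1cc([C@H]2Oc3c(OC)cc(Br)cc3[C@@H]2CO[Si](C)(C)C(C)(C)C)cc(OC)c1OCOC | intermediate
19 | acrylic acid | C=CC(=O)O | starting material
20 | (2E)-3-[(2S,3R)-3-{[(tert-butyldimethylsilyl)oxy]methyl}-2-[3,5-dimethoxy-4-(methoxymethoxy)phenyl]-7-methoxy-2,3-dihydro-1-benzofuran-5-yl]prop-2-enoic acid | COc1cc([C@H]2Oc3c(OC)cc(/C=C/C(=O)O)cc3[C@@H]2CO[Si](C)(C)C(C)(C)C)cc(OC)c1OCOC | intermediate
21 | (2E)-3-[(2S,3R)-2-(4-hydroxy-3,5-dimethoxyphenyl)-3-(hydroxymethyl)-7-methoxy-2,3-dihydro-1-benzofuran-5-yl]prop-2-enoic acid | COc1cc([C@H]2Oc3c(OC)cc(/C=C/C(=O)O)cc3[C@@H]2CO)cc(OC)c1O | target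

## Step count and least certain steps

Total: 12 steps. Longest linear sequence: 7 steps (steps 6, 7, 8, 9, 10, 11, 12 from syringaldehyde). The ring-A branch (steps 1–3) and the sulfide branch (steps 4–5) are shorter.

**Step 10 (key step; the one step that extends known chemistry).**
- Most likely failure: insufficient relative topicity in the ylide addition. Unlike the carbonyl-stabilised cases, the betaine cannot revert or equilibrate, so any syn betaine closes to the cis ring.
- Consequence: a cis isomer must be removed at the stage of 18, because later epimerisation at C2 would turn it into the enantiomer of the target and lower the enantiomeric purity.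
- Further hazards: incomplete face discrimination on the ylide, tautomerisation of the alkyl quinone methide before capture, and O-benzylation of the phenoxide by the sulfonium salt.
- Fallback (known reactions only), from 2 and 13, rejoining at 18:
  - The phenol of 2 is benzylated with 13 (K2CO3, DMF) to give aryl benzyl ether F1.
  - Coupling of its aryl iodide with ethyl diazoacetate under zerovalent palladium (Pd(PPh3)4, Ag2CO3, Et3N, toluene, rt; the bromide is untouched) gives aryldiazoacetate F2.
  - Enantioselective intramolecular carbene insertion into the benzylic C–H bond with a chiral dirhodium tetracarboxylate (Rh2(S-PTTL)4 or its mirror image, whichever gives 2S) closes ring B to cis ester F3.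
  - NaOEt in EtOH epimerises C3 to trans ester F4.
  - LiBH4 reduces the ester to alcohol F5.
  - TBSCl and imidazole give 18.

**Step 3.**
- Most likely failure: loss of the silyl ether under the sulfinic acid, or diversion of the ortho-hydroxybenzyl cation by proton loss toward an enol ether and on to a benzofuran. The β-silyloxy group slows ionisation and lengthens exposure.
- Fallback, from 5, rejoining at 18: the phenol of 5 is converted selectively into aryl tert-butyl carbonate F6 (Boc2O, i-Pr2NEt, catalytic DMAP, CH2Cl2, 0 °C). Treating F6 with KOt-Bu at −78 °C in the presence of ylide 16 pre-formed from 14 triggers carbonate migration to the benzylic oxygen and loss of tert-butyl carbonate. This releases the same quinone methide 15 under base without any acid step, and annulation then gives 18.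

**Step 2.**
- Most likely failure: incomplete iodine–magnesium exchange on the electron-rich magnesium phenoxide with protonation back to 1; enolisation of the aldehyde; or silyl migration from the primary to the secondary oxygen in the magnesium alkoxide before quench.
- Fallback, from 1, rejoining at 5: ortho-selective hydroxyalkylation of the bromomagnesium phenoxide of 1 (EtMgBr, then solvent change to CH2Cl2) with aldehyde 3. The chelated phenoxide attacks the aldehyde through its free ortho carbon and gives 5 directly, without the iodide and without an aryl Grignard reagent. No new compound is involved.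

**Step 11.**
- Most likely failure: slow oxidative addition to the electron-rich aryl bromide at the temperature needed, with catalyst decomposition and protodebromination.
- Fallback, from 18, rejoining at 20: bromine–lithium exchange (n-BuLi, THF, −78 °C) and formylation with DMF give aldehyde F7. Knoevenagel–Doebner condensation with malonic acid (pyridine, catalytic piperidine, 85 °C) then gives the E acid 20 without palladium.

**Step 12.**
- Most likely failure: acid-promoted ionisation of the C2–O bond going on to irreversible products (elimination or capture by water) before the phenolic acetal is fully cleaved, since the acetal requires more forcing conditions than the silyl ether.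
- Fallback, from 20, rejoining at 21: staged deprotection. HF·pyridine (THF, 0 °C) removes the silyl group to give hydroxy acid F8. The acetal is then cleaved under aprotic conditions with bromotrimethylsilane (CH2Cl2, −30 °C) followed by aqueous NaHCO3 work-up.

Further compounds

F1 | step 10 | 5-bromo-2-{[3,5-dimethoxy-4-(methoxymethoxy)phenyl]methoxy}-1-iodo-3-methoxybenzene | COCOc1c(OC)cc(COc2c(I)cc(Br)cc2OC)cc1OC
F2 | step 10 | ethyl 2-(5-bromo-2-{[3,5-dimethoxy-4-(methoxymethoxy)phenyl]methoxy}-3-methoxyphenyl)-2-diazoacetate | CCOC(=O)C(=[N+]=[N-])c1cc(Br)cc(OC)c1OCc1cc(OC)c(OCOC)c(OC)c1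
F3 | step 10 | ethyl (2S,3R)-5-bromo-2-[3,5-dimethoxy-4-(methoxymethoxy)phenyl]-7-methoxy-2,3-dihydro-1-benzofuran-3-carboxylate (cis) | COc1cc([C@H]2Oc3c(OC)cc(Br)cc3[C@H]2C(=O)OCC)cc(OC)c1OCOC
F4 | step 10 | ethyl (2S,3S)-5-bromo-2-[3,5-dimethoxy-4-(methoxymethoxy)phenyl]-7-methoxy-2,3-dihydro-1-benzofuran-3-carboxylate (trans) | COc1cc([C@H]2Oc3c(OC)cc(Br)cc3[C@@H]2C(=O)OCC)cc(OC)c1OCOC
F5 | step 10 | [(2S,3R)-5-bromo-2-[3,5-dimethoxy-4-(methoxymethoxy)phenyl]-7-methoxy-2,3-dihydro-1-benzofuran-3-yl]methanol | COc1cc([C@H]2Oc3c(OC)cc(Br)cc3[C@@H]2CO)cc(OC)c1OCOC
F6 | step 3 | rac-4-bromo-2-{2-[(tert-butyldimethylsilyl)oxy]-1-hydroxyethyl}-6-methoxyphenyl tert-butyl carbonate | COc1cc(Br)cc(C(O)CO[Si](C)(C)C(C)(C)C)c1OC(=O)OC(C)(C)C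
F0 | step 2 | none | none
F7 | step 11 | (2S,3R)-3-{[(tert-butyldimethylsilyl)oxy]methyl}-2-[3,5-dimethoxy-4-(methoxymethoxy)phenyl]-7-methoxy-2,3-dihydro-1-benzofuran-5-carbaldehyde | COc1cc([C@H]2Oc3c(OC)cc(C=O)cc3[C@@H]2CO[Si](C)(C)C(C)(C)C)cc(OC)c1OCOC
F8 | step 12 | (2E)-3-[(2S,3R)-2-[3,5-dimethoxy-4-(methoxymethoxy)phenyl]-3-(hydroxymethyl)-7-methoxy-2,3-dihydro-1-benzofuran-5-yl]prop-2-enoic acid | COc1cc([C@H]2Oc3c(OC)cc(/C=C/C(=O)O)cc3[C@@H]2CO)cc(OC)c1OCOC
A1 | alternative 1 | 4-{(E)-2-[5-(dimethoxymethyl)-2-hydroxy-3-methoxyphenyl]ethenyl}-2,6-dimethoxyphenyl 2,2-dimethylpropanoate | COc1cc(/C=C/c2cc(C(OC)OC)cc(OC)c2O)cc(OC)c1OC(=O)C(C)(C)C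
A2 | alternative 1 | methyl (2S,3S)-5-(dimethoxymethyl)-2-[3,5-dimethoxy-4-(2,2-dimethylpropanoyloxy)phenyl]-7-methoxy-2,3-dihydro-1-benzofuran-3-carboxylate (trans) | COc1cc([C@H]2Oc3c(OC)cc(C(OC)OC)cc3[C@@H]2C(=O)OC)cc(OC)c1OC(=O)C(C)(C)C
A3 | alternative 2 | (2R)-2-(5-bromo-2-hydroxy-3-methoxyphenyl)-1-(4-hydroxy-3,5-dimethoxyphenyl)propane-1,3-diol (either C1 epimer) | COc1cc(C(O)[C@@H](CO)c2cc(Br)cc(OC)c2O)cc(OC)c1O
A4 | alternative 2 | 4-[(2S,3R)-5-bromo-3-(hydroxymethyl)-7-methoxy-2,3-dihydro-1-benzofuran-2-yl]-2,6-dimethoxyphenol (trans) | COc1cc([C@H]2Oc3c(OC)cc(Br)cc3[C@@H]2CO)cc(OC)c1O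
A5 | alternative 3 | tert-butyldimethyl{[(2E)-3-(4,4,5,5-tetramethyl-1,3,2-dioxaborolan-2-yl)prop-2-en-1-yl]oxy}silane | CC(C)(C)[Si](C)(C)OC/C=C/B1OC(C)(C)C(C)(C)O1
A6 | alternative 3 | 5-bromo-1,3-dimethoxy-2-(methoxymethoxy)benzene | COCOc1c(OC)cc(Br)cc1OC
A7 | alternative 3 | 2-[3-iodo-5-methoxy-4-(methoxymethoxy)phenyl]-1,3-dioxolane | COCOc1c(I)cc(C2OCCO2)cc1OC
A8 | alternative 3 | 2-[(1S,2R)-3-[(tert-butyldimethylsilyl)oxy]-1-[3,5-dimethoxy-4-(methoxymethoxy)phenyl]-2-[5-(1,3-dioxolan-2-yl)-3-methoxy-2-(methoxymethoxy)phenyl]propyl]-4,4,5,5-tetramethyl-1,3,2-dioxaborolane | COc1cc([C@@H](B2OC(C)(C)C(C)(C)O2)[C@@H](CO[Si](C)(C)C(C)(C)C)c2cc(C3OCCO3)cc(OC)c2OCOC)cc(OC)c1OCOC
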